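The δ-lactone (C7 to O to C20) and cyclohexane ring C (C8, C9, C11–C14) are disconnected together. Both arise in one photochemical Wolff ring contraction of a 2-diazocycloheptanone in which C7 is still a ring ketone between diazo carbon C8 and C14: loss of N2 moves C14 from C7 to C8, contracts the ring to ring C and extrudes C7 as a ketene, which the C20 hydroxyl on the neighbouring quaternary C10 traps as the lactone; ketonisation then sets C8. The step exploits the exocyclic carboxyl carbon C7 on C8 of ring C and its ester link to C20. The precursor is assembled by Mukaiyama–Michael union of two enantioenriched enone fragments (rings A and C).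

Key step: step 12

Remark on labels: C1–C20 are the positions of the ent-kaurane skeleton to which the target formally belongs. Ring A is C1–C5 and C10 (C1 ketone, C3–O–C6 ether bridge, C4 gem-dimethyl, C6 on C5). C20H2–O–C7(=O) is the lactone. Ring C is C8, C9, C11–C14. C13 carries C16(=C17H2)–C15O2H. In these labels the target is 3R,5R,8S,9R,10S,13R.

Remark on ligands: the BINAP enantiomer quoted in steps 3 and 5 is the one expected by analogy with the parent cycloalkenones; in each case the enantiomer that gives the drawn center is meant.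

Step 1
Reactants: 1 cycloheptanone
Product: 2 cyclohepta-2,6-dien-1-one
Conditions: IBX (2-iodoxybenzoic acid, 2.5 equiv), DMSO/fluorobenzene, 70 °C
Reagents that add atoms: none
Why: IBX dehydrogenation of the ketone on both α,β-sides should give the cross-conjugated dienone, with stoichiometry and temperature chosen to stop before tropone.

Step 2
Reactants: 3 tert-butyldimethyl(prop-2-yn-1-yloxy)silane
Product: 4 tert-butyldimethyl{[2-(4,4,5,5-tetramethyl-1,3,2-dioxaborolan-2-yl)prop-2-en-1-yl]oxy}silane
Conditions: CuCl (5 mol %), 1,3-dimesitylimidazolinium chloride (5 mol %), NaOt-Bu (10 mol %), B2pin2, MeOH, THF, 0 °C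
Reagents that add atoms: bis(pinacolato)diboron CC1(C)OB(OC1(C)C)B2OC(C)(C)C(C)(C)O2
Why: Copper-catalysed protoboration of the terminal alkyne with an N-aryl carbene ligand and a propargylic oxygen should place boron on the internal carbon, and methanol protonates the alkenylcopper.

Step 3
Reactants: 2 cyclohepta-2,6-dien-1-one; 4 alkenyl boronate
Product: 5 (6R)-6-{3-[(tert-butyldimethylsilyl)oxy]prop-1-en-2-yl}cyclohept-2-en-1-one
Conditions: [Rh(OH)(cod)]2 (2.5 mol %), (R)-BINAP (6 mol %), KOH (0.3 equiv), dioxane/H2O 10:1, 40 °C, 2 in excess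
Reagents that add atoms: none
Why: Rhodium-catalysed asymmetric conjugate alkenylation (Hayashi–Miyaura reaction) of one of the two equivalent enone termini sets C13 (R) by ligand-controlled face selection, and excess dienone limits double addition.

Step 4
Reactants: 6 4,4-dimethylcyclohex-2-en-1-one
Product: 7 4,4-dimethylcyclohexa-2,5-dien-1-one
Conditions: IBX (1.5 equiv), DMSO, 80 °C
Reagents that add atoms: none
Why: IBX dehydrogenation on the only enolisable side of the enone should give the symmetric dienone.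

Step 5
Reactants: 7 4,4-dimethylcyclohexa-2,5-dien-1-one
Product: 8 (5R)-5-ethenyl-4,4-dimethylcyclohex-2-en-1-one
Conditions: [Rh(cod)2]BF4 (3 mol %), (R)-BINAP (3.3 mol %), CH2=CHBF3K (1.3 equiv), toluene/H2O 4:1, 100 °C
Reagents that add atoms: potassium vinyltrifluoroborate C=C[B-](F)(F)F.[K+]
Why: Rhodium-catalysed asymmetric conjugate vinylation desymmetrises the dienone, the ligand choosing terminus and face to set C5 (R), and the more hindered product enone should not react again.

Step 6
Reactants: 8 (5R)-5-ethenyl-4,4-dimethylcyclohex-2-en-1-one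
Product: 9 (5S,6R)-5-ethenyl-6-(hydroxymethyl)-4,4-dimethylcyclohex-2-en-1-one
Conditions: LiN(SiMe3)2 (1.05 equiv), THF, −78 °C; CH2O (gas, from cracked paraformaldehyde), −78 °C; aq NH4Cl
Reagents that add atoms: formaldehyde C=O
Why: C10 is the only enolisable position (C2 is vinylic, C4 quaternary), and the lithium enolate adds to formaldehyde (aldol) anti to the C5 vinyl group; this C10 configuration is erased again in step 8.

Step 7
Reactants: 9 (5S,6R)-5-ethenyl-6-(hydroxymethyl)-4,4-dimethylcyclohex-2-en-1-one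
Product: 11 (5S,6R)-5,6-bis(hydroxymethyl)-4,4-dimethylcyclohex-2-en-1-one, via keto aldehyde 10 (not isolated)
Conditions: O3, CH2Cl2/MeOH 4:1, −78 °C; Me2S; then NaBH4 (1 equiv), −78 °C
Reagents that add atoms: ozone [O-][O+]=O
Why: Ozonolysis cleaves the electron-rich vinyl group much faster than the hindered electron-poor enone, and borohydride at −78 °C reduces the aldehyde but not the conjugated ketone, so C5 is kept.

Step 8
Reactants: 11 (5S,6R)-5,6-bis(hydroxymethyl)-4,4-dimethylcyclohex-2-en-1-one
Product: 12 (3R)-4,4-dimethyl-1-[(triethylsilyl)oxy]-2,3-bis{[(triethylsilyl)oxy]methyl}cyclohexa-1,5-diene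
Conditions: Et3SiOTf (3.6 equiv), Et3N (5 equiv), CH2Cl2, −78 to 0 °C
Reagents that add atoms: triethylsilyl trifluoromethanesulfonate CC[Si](CC)(CC)OS(=O)(=O)C(F)(F)F
Why: O-silylation of both primary alcohols and soft enolisation toward C10, the only α-hydrogen, should give a single cross-conjugated siloxydiene in which C10 is sp2.

Step 9
Reactants: 12 siloxydiene; 5 (6R)-6-{3-[(tert-butyldimethylsilyl)oxy]prop-1-en-2-yl}cyclohept-2-en-1-one
Product: 13 (5R,6S)-6-[(1R,5R)-5-{3-[(tert-butyldimethylsilyl)oxy]prop-1-en-2-yl}-3-[(triethylsilyl)oxy]cyclohept-2-en-1-yl]-4,4-dimethyl-5,6-bis{[(triethylsilyl)oxy]methyl}cyclohex-2-en-1-one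
Conditions: 12 (1.3 equiv), Tf2NH (5 mol %), CH2Cl2, −78 °C; Et3N quench
Reagents that add atoms: none
Why: Mukaiyama–Michael addition in which Et3SiNTf2 formed in situ activates the enone, C10 attacks C9 on the ring A face anti to the pseudoaxial C5 CH2OSiEt3 group (sets C10 with C20 cis to C6), an open antiperiplanar transition state with H9 over ring A sets C9, and silyl transfer delivers the C7=C8 enol ether regiospecifically.

Step 10
Reactants: 13 silyl enol ether
Product: 15 (5R,6S)-6-[(1S,5R)-5-{3-[(tert-butyldimethylsilyl)oxy]prop-1-en-2-yl}-2-diazo-3-oxocycloheptyl]-4,4-dimethyl-5,6-bis{[(triethylsilyl)oxy]methyl}cyclohex-2-en-1-one, via trifluoroacetyl ketone 14 (not isolated)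
Conditions: (CF3CO)2O, pyridine, CH2Cl2, −20 to 0 °C; evaporate; MsN3, Et3N, H2O (1 equiv), MeCN, rt
Reagents that add atoms: methanesulfonyl azide CS(=O)(=O)N=[N+]=[N-]; trifluoroacetic anhydride O=C(OC(=O)C(F)(F)F)C(F)(F)F (trifluoroacetyl group of 14 only)
Why: C-trifluoroacetylation of the enol silane at C8 followed by detrifluoroacetylative diazo transfer (Regitz type) places the diazo group on the hindered C8 without a free C8 enolate that could undergo retro-Michael cleavage.

Step 11
Reactants: 15 silylated diazo ketone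
Product: 17 (1R,2S,5R)-2-[(1S,5R)-2-diazo-5-(3-hydroxyprop-1-en-2-yl)-3-oxocycloheptyl]-2-(hydroxymethyl)-8,8-dimethyl-6-oxabicyclo[3.2.1]octan-3-one, via triol enone 16 (not isolated)
Conditions: Bu4NF (3.5 equiv), AcOH (1.5 equiv), THF, 0 °C to rt
Reagents that add atoms: none
Why: Fluoride removes the three silyl groups and the freed C6 alkoxide adds 5-exo-trig to C3 of the enone (oxa-Michael), the tether allowing only the bridge cis to C6 so that C3 is set (R), while the acetic acid buffer curbs retro-aldol loss of formaldehyde.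

Step 12
Reactants: 17 oxa-bridged diazo ketone
Product: 20 spiro lactone alcohol (3R,5R,8S,9R,10S,13R) carrying 3-hydroxyprop-1-en-2-yl on C13, via ketene 18 (not isolated), via lactone enol 19 (not isolated)
Conditions: hν (365 nm LED), THF (0.005 M), 0–20 °C
Reagents that add atoms: none
Why: Direct irradiation of the s-cis-locked 2-diazocycloheptanone expels N2 with concerted 1,2-shift of C14 from C7 to C8 (photochemical Wolff rearrangement), so the seven-membered ring contracts to cyclohexane ring C while C7 leaves the ring as a ketene. The closest known reaction type is the photo-Wolff ring contraction of cyclic α-diazo ketones with capture of the ketene by an internal hydroxyl group. Ring C is thus closed by ring contraction, and the δ-lactone by 6-exo-dig addition of the C20 hydroxyl (held on the adjacent quaternary C10) to ketene carbon C7, which gives lactone enol 19. The one new stereocenter, C8, is set by kinetic ketonisation of 19: the proton should arrive on the convex face syn to H9, because the other face is screened by the pseudoaxial ring A substituent on spiro C10 and by the axial hydrogens of ring C, and this gives the cis-fused lactone; C9, C10 and C13 are not touched. The step needs the Wolff shift to win over carbene 1,2-H shift and O–H insertion, which the fixed s-cis geometry and metal-free photolysis should secure, and it needs C20–OH rather than the remote allylic C15–OH to trap the ketene, which the six-membered transition state should secure.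

Step 13
Reactants: 20 spiro lactone alcohol
Product: 22 target acid 2-[(3R,5R,8S,9R,10S,13R)-spiro lactone-13-yl]prop-2-enoic acid, via enal 21 (not isolated)
Conditions: TEMPO (10 mol %), NaClO2 (2.5 equiv), NaOCl (3 mol %), MeCN/phosphate buffer pH 6.7, 35 °C
Reagents that add atoms: sodium chlorite [Na+].[O-]Cl=O
Why: TEMPO/chlorite oxidation takes the only remaining alcohol, the primary allylic C15–OH, through enal 21 to the acrylic acid (oxoammonium oxidation, then Pinnick-type oxidation) under buffered conditions that should leave the lactone, C8 and the β-alkoxy ketone untouched.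

Compound list

1 | cycloheptanone | O=C1CCCCCC1 | starting material
2 | cyclohepta-2,6-dien-1-one | O=C1C=CCCC=C1 | intermediate
3 | tert-butyldimethyl(prop-2-yn-1-yloxy)silane | C#CCO[Si](C)(C)C(C)(C)C | starting material
4 | tert-butyldimethyl{[2-(4,4,5,5-tetramethyl-1,3,2-dioxaborolan-2-yl)prop-2-en-1-yl]oxy}silane | C=C(CO[Si](C)(C)C(C)(C)C)B1OC(C)(C)C(C)(C)O1 | intermediate
5 | (6R)-6-{3-[(tert-butyldimethylsilyl)oxy]prop-1-en-2-yl}cyclohept-2-en-1-one | C=C(CO[Si](C)(C)C(C)(C)C)[C@@H]1CCC=CC(=O)C1 | intermediate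
6 | 4,4-dimethylcyclohex-2-en-1-one | CC1(C)CCC(=O)C=C1 | starting material
7 | 4,4-dimethylcyclohexa-2,5-dien-1-one | CC1(C)C=CC(=O)C=C1 | intermediate
8 | (5R)-5-ethenyl-4,4-dimethylcyclohex-2-en-1-one | C=C[C@@H]1C(C)(C)C=CC(=O)C1 | intermediate
9 | (5S,6R)-5-ethenyl-6-(hydroxymethyl)-4,4-dimethylcyclohex-2-en-1-one (trans) | C=C[C@@H]1C(C)(C)C=CC(=O)[C@H]1CO | intermediate
10 | keto aldehyde, (1S,6R)-6-(hydroxymethyl)-2,2-dimethyl-5-oxocyclohex-3-ene-1-carbaldehyde | O=C[C@@H]1C(C)(C)C=CC(=O)[C@H]1CO | intermediate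
11 | (5S,6R)-5,6-bis(hydroxymethyl)-4,4-dimethylcyclohex-2-en-1-one | OC[C@@H]1C(C)(C)C=CC(=O)[C@H]1CO | intermediate
12 | (3R)-4,4-dimethyl-1-[(triethylsilyl)oxy]-2,3-bis{[(triethylsilyl)oxy]methyl}cyclohexa-1,5-diene | CC[Si](CC)(CC)OC[C@@H]1C(C)(C)C=CC(O[Si](CC)(CC)CC)=C1CO[Si](CC)(CC)CC | intermediate
13 | (5R,6S)-6-[(1R,5R)-5-{3-[(tert-butyldimethylsilyl)oxy]prop-1-en-2-yl}-3-[(triethylsilyl)oxy]cyclohept-2-en-1-yl]-4,4-dimethyl-5,6-bis{[(triethylsilyl)oxy]methyl}cyclohex-2-en-1-one | C=C(CO[Si](C)(C)C(C)(C)C)[C@@H]1CC[C@H](C=C(O[Si](CC)(CC)CC)C1)[C@]2(CO[Si](CC)(CC)CC)C(=O)C=CC(C)(C)[C@H]2CO[Si](CC)(CC)CC | intermediate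
14 | trifluoroacetyl ketone, the ketone of 13 carrying COCF3 on C8 (C8 epimers in equilibrium with the enol) | C=C(CO[Si](C)(C)C(C)(C)C)[C@@H]1CC[C@H](C(C(=O)C(F)(F)F)C(=O)C1)[C@]2(CO[Si](CC)(CC)CC)C(=O)C=CC(C)(C)[C@H]2CO[Si](CC)(CC)CC | intermediate
15 | (5R,6S)-6-[(1S,5R)-5-{3-[(tert-butyldimethylsilyl)oxy]prop-1-en-2-yl}-2-diazo-3-oxocycloheptyl]-4,4-dimethyl-5,6-bis{[(triethylsilyl)oxy]methyl}cyclohex-2-en-1-one | C=C(CO[Si](C)(C)C(C)(C)C)[C@@H]1CC[C@H](C(=[N+]=[N-])C(=O)C1)[C@]2(CO[Si](CC)(CC)CC)C(=O)C=CC(C)(C)[C@H]2CO[Si](CC)(CC)CC | intermediate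
16 | triol enone, (5R,6S)-6-[(1S,5R)-2-diazo-5-(3-hydroxyprop-1-en-2-yl)-3-oxocycloheptyl]-5,6-bis(hydroxymethyl)-4,4-dimethylcyclohex-2-en-1-one | C=C(CO)[C@@H]1CC[C@H](C(=[N+]=[N-])C(=O)C1)[C@]2(CO)C(=O)C=CC(C)(C)[C@H]2CO | intermediate
17 | (1R,2S,5R)-2-[(1S,5R)-2-diazo-5-(3-hydroxyprop-1-en-2-yl)-3-oxocycloheptyl]-2-(hydroxymethyl)-8,8-dimethyl-6-oxabicyclo[3.2.1]octan-3-one | C=C(CO)[C@@H]1CC[C@H](C(=[N+]=[N-])C(=O)C1)[C@]2(CO)C(=O)C[C@H]3OC[C@@H]2C3(C)C | intermediate
18 | ketene, ring-contracted cyclohexylidene ketene (C8=C7=O on ring C; 9R,13R; ring A unit and C20–OH as in 17) | C=C(CO)[C@@H]1CC[C@H](C(=C=O)C1)[C@]2(CO)C(=O)C[C@H]3OC[C@@H]2C3(C)C | intermediate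
19 | lactone enol, C7(OH)=C8 enol tautomer of lactone 20 | C=C(CO)[C@@H]1CC[C@@H]2C(C1)=C(O)OC[C@]23C(=O)C[C@H]4OC[C@@H]3C4(C)C | intermediate
20 | spiro lactone alcohol: δ-lactone (C7 carbonyl, O, C20) cis-fused to cyclohexane ring C and spiro-linked at C10 to the 8,8-dimethyl-6-oxabicyclo[3.2.1]octan-3-one unit, 3-hydroxyprop-1-en-2-yl on C13; 3R,5R,8S,9R,10S,13R | C=C(CO)[C@@H]1CC[C@@H]2[C@H](C1)C(=O)OC[C@]21C(=O)C[C@H]2OC[C@@H]1C2(C)C | intermediate
21 | enal, as 20 with 3-oxoprop-1-en-2-yl on C13 | C=C(C=O)[C@@H]1CC[C@@H]2[C@H](C1)C(=O)OC[C@]21C(=O)C[C@H]2OC[C@@H]1C2(C)C | intermediate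
22 | target acid CNP0268721.2, 2-substituted prop-2-enoic acid on C13 of the spiro lactone; 3R,5R,8S,9R,10S,13R | C=C(C(=O)O)[C@@H]1CC[C@@H]2[C@H](C1)C(=O)OC[C@]21C(=O)C[C@H]2OC[C@@H]1C2(C)C | target

Total step count: 13. Longest linear sequence: 10 steps (steps 4 to 13, from 6).

Steps most likely to fail

Step 9. The union may suffer from poor facial selectivity at C9, from low reactivity of the tetrasubstituted enol ether toward a plain enone, or from a second, intramolecular Michael addition of the new C7=C8 enol ether onto C3 of ring A (formal [4+2] closure). The fallback sets out from 5 (with 12) and comes back to the route at 15. Morita–Baylis–Hillman reaction of 5 with aqueous formaldehyde (DMAP, THF/H2O) would give the 2-(hydroxymethyl) enone F1. Dess–Martin oxidation would give the 2-formyl enone F2, a doubly activated acceptor that should take up siloxydiene 12 at −78 °C in CH2Cl2 without a strong Lewis acid. After aqueous work-up this would give the 2-(hydroxymethylene) ketone F3, whose C8 enol is a stabilised 1,3-dicarbonyl unit and should not add to C3. Deformylative diazo transfer (MsN3, Et3N, MeCN) would then give 15.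

Step 12. The carbene may undergo 1,2-hydrogen shift or insertion into the free C20 O–H bond before the Wolff shift, or ketonisation may take place from the wrong face. The fallback sets out from 15 and comes back at 20; it separates ring contraction from lactone closure. Irradiation of 15 at 450 nm in THF/MeOH would trap the ketene intermolecularly as the ring-contracted methyl ester F4. Here C8 is set by ketonisation of the ester enol anti to the bulky C9 substituent, which again should place C7 cis to C10. Bu4NF/AcOH would remove the silyl groups and close the oxa-bridge to give the hydroxy ester F5. F5 should lactonise to 20 on warming with PPTS in toluene.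

Step 11. Retro-aldol loss of formaldehyde from the C10 hydroxymethyl ketone may occur, or the C20 alkoxide may compete with the C6 alkoxide for oxa-Michael closure onto C3. The fallback sets out from 15 and comes back at 20; it acylates C20–O before any base is used. PPTS in MeOH at 0 °C would remove only the two triethylsilyl ethers to give the diol diazo ketone F6. Wolff ring contraction and lactonisation with 450 nm light, which the ring A enone does not absorb, would give the lactone enone F7. Bu4NF in THF would then free C6–OH and C15–OH, and the C6 alkoxide should close the oxa-bridge to give 20.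

Further compounds

F1 | step 9 | (6R)-6-{3-[(tert-butyldimethylsilyl)oxy]prop-1-en-2-yl}-2-(hydroxymethyl)cyclohept-2-en-1-one | C=C(CO[Si](C)(C)C(C)(C)C)[C@@H]1CCC=C(CO)C(=O)C1
F2 | step 9 | (6R)-6-{3-[(tert-butyldimethylsilyl)oxy]prop-1-en-2-yl}-2-formylcyclohept-2-en-1-one | C=C(CO[Si](C)(C)C(C)(C)C)[C@@H]1CCC=C(C=O)C(=O)C1
F3 | step 9 | 2-(hydroxymethylene) ketone, analogue of 15 with =CH–OH on C8 in place of the diazo group | C=C(CO[Si](C)(C)C(C)(C)C)[C@@H]1CC[C@H](C(=CO)C(=O)C1)[C@]2(CO[Si](CC)(CC)CC)C(=O)C=CC(C)(C)[C@H]2CO[Si](CC)(CC)CC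
F4 | step 12 | ring-contracted methyl ester, methyl cyclohexanecarboxylate with C7 cis to C10 on ring C, silyl ethers intact; 5R,8S,9R,10S,13R | C=C(CO[Si](C)(C)C(C)(C)C)[C@@H]1CC[C@H]([C@H](C1)C(=O)OC)[C@]2(CO[Si](CC)(CC)CC)C(=O)C=CC(C)(C)[C@H]2CO[Si](CC)(CC)CC
F5 | step 12 | hydroxy ester, desilylated methyl ester with closed C3–O–C6 bridge; 3R,5R,8S,9R,10S,13R | C=C(CO)[C@@H]1CC[C@H]([C@H](C1)C(=O)OC)[C@]2(CO)C(=O)C[C@H]3OC[C@@H]2C3(C)C
F6 | step 11 | diol diazo ketone, 15 without the two triethylsilyl groups | C=C(CO[Si](C)(C)C(C)(C)C)[C@@H]1CC[C@H](C(=[N+]=[N-])C(=O)C1)[C@]2(CO)C(=O)C=CC(C)(C)[C@H]2CO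
F7 | step 11 | lactone enone, cis-fused spiro lactone with ring A enone, free C6–OH and C15–O silyl ether; 5R,8S,9R,10S,13R | C=C(CO[Si](C)(C)C(C)(C)C)[C@@H]1CC[C@@H]2[C@H](C1)C(=O)OC[C@]23C(=O)C=CC(C)(C)[C@H]3CO
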